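(All runs were generated by integration for an exercise; scatter was added.)

The ratio of protic impurity to starting material in this flask is 0.200, between the theta run's 0.135 and the gamma run's 0.300.

| flask | starting material | protic impurity | remark | time |
|---|---|---|---|---|
| theta | 2 M | 0.27 M | run made earlier |  |
| gamma | 2 M | 0.60 M | run made earlier |  |
| epsilon | 1 M | 0.40 M | run made earlier |  |
| flask | 2.0 M | 0.400 M |  | 3.0 d |

| theta: time / d | theta: target / % | gamma: time / d | gamma: target / % | epsilon: time / d | epsilon: target / % |
|---|---|---|---|---|---|
| 0.0208 | 10.4 | 0.0208 | 9.2 | 0.0208 | 9.1 |
| 0.0833 | 11.9 | 0.0833 | 9.5 | 0.0833 | 7.6 |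
| 0.250 | 11.3 | 0.250 | 8.8 | 0.250 | 7.7 |
| 0.833 | 10.2 | 0.833 | 8.7 | 0.833 | 7.8 |
| 2.50 | 11.0 | 2.50 | 8.8 | 2.50 | 7.8 |

(readings scatter by 0.3 percentage points)



- the moment within 3.0 d at which there is most target
- the amount of target, in percent of the starting material charged, at that time
- earliest time at which at least nineteen twentieths of that best amount are there
- latest time at which they still are, in d

A first guess takes the late target as a constant percentage of the charge. The objection is immediate: the late readings of theta and gamma, 11.0% and 8.8%, differ by 2.2 percentage points, against a scatter of 0.3 points.

A better guess supposes that each protic impurity removes one starting material for good, as the limiting reagent of a side reaction, and that the remainder divides in constant proportion. Dividing the mean of each run's last two readings by one minus its ratio gives 12.3% for theta, 12.5% for gamma and 13.0% for epsilon. Their mean, 12.6%, is the plateau share: the part of the starting material spared by the impurity that stands as target in the late readings.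

But epsilon holds half the starting material of theta, so the share might depend on concentration. The spread of 0.5 points between epsilon and gamma is near the scatter of one reading, which lets the objection go. The plateau reckoned for the flask is then 10.1%.

The plateau is not the peak. The highest readings of theta and gamma, both at this charge of starting material, stand a mean factor 1.10 above their plateaus, so this reckoning gives 11.1%. Each of those readings carries the scatter, yet the reckoned threshold of 10.6% stands above the reckoned plateau, so by this reckoning the window closes.

The forecast, holding that early readings “show a real overshoot”, gives 10.8% at 1.5 h, with a window from 0.5 h to 0.2 d; its plateau is 9.7%, this reckoning's 10.1%.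

The flask gives 11.0% at 1.13 h, and the asked window runs from 0.582 h to 0.134 d.

    starting material ⇌ target (K = 0.640, k = 0.0110 min⁻¹)
    target ⇌ isomer of the product A (K = 2.10, k = 0.0610 min⁻¹)
    isomer of the product A ⇌ isomer of the product B (K = 1.50, k = 0.0390 min⁻¹)
    2 starting material → homo dimer (k = 2.10 × 10⁻⁵ M⁻¹ min⁻¹)
    starting material + protic impurity → quenched substrate (k = 0.0790 M⁻¹ min⁻¹)

At 3.00 d the flask holds 20.0% quenched substrate, with protic impurity at 0%. The plateau share gives 10.1% of target there, and the flask holds 10.1%. In the neighbouring flask with 1.6 M of protic impurity, the same share gives 2.52%, and that flask holds 2.55% of target at 3.00 d.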